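## Structural features

The target (C36H26O19) is a linear chain of six benzene rings, A to F, joined by five diaryl ether oxygens and carrying fourteen free phenolic hydroxyls. It has no stereocentre, so no step has to control configuration. Taking C4 of each ring as the carbon between the hydroxyl carbons C3 and C5, and C1 as the carbon para to it, every ether oxygen joins C4 of one ring to C1 of the next. Ring A ends in a free C1 hydroxyl (2,4,6-trihydroxyphenyl), and ring F is a 3,4,5-trihydroxyphenyl ring attached through C1. The free polyphenol is fragile: the pyrogallol ring F and the para-dioxygenated rings B to E are oxidised to quinones by air, fastest as phenoxides, and every ring is nucleophilic enough to be C-alkylated by carbocations. The real difficulty is the five ether bonds at C4, each on an electron-rich carbon flanked by two oxygenated ortho carbons, where SNAr has no activation and metal-mediated aryl–oxygen coupling is hindered. In addition, the C1 oxygen must be told apart from the C3 and C5 oxygens in five nearly identical rings. The key step exploits the fact that each of rings A to E is a 1,3,5-trioxygenated ring with a fourth oxygen on C4. C4 of ring E with its ether oxygen is carried as an aryloxymethyl carbon, C3 and C5 as the lactone carbonyl and ring-oxygen carbons of a pyran-2-one, and C1 as its alkoxy carbon, so the ether is made at a primary sp3 carbon and the benzene ring is closed afterwards through the C3–C4 bond.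

## Logic of the disconnections

35 from 34. Eleven O–CH3 bonds and one O–CH2Ph bond are cut; no skeletal bond changes. They are cut last because the free tetradecaphenol is air-sensitive and should be handled only once. The gain is that every earlier compound is a stable ether that can be chromatographed. The forward step must cleave twelve alkyl aryl ethers completely, leave the diaryl ethers alone and keep the benzyl cation off the rings, which calls for a cation scavenger and an oxygen-free work-up.

34 from 31. The C3–C4 bond of ring A is cut and ring A is unfolded into the lactone ring of 31: C4 becomes the OCH2 carbon, C3 the lactone carbonyl carbon, C5 the ring-oxygen carbon and C1 the benzyloxy carbon. The cut is made there because it turns the hindered A–B diaryl ether into an alkyl aryl ether at a primary carbon. The forward step must open the lactone with alkoxide and close through the OCH2 carbanion, with aromatisation as the driving force.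

31 from 30 and 5. The O–CH2 bond between the C1 oxygen of ring B and the future C4 of ring A is cut. This is where the future diaryl ether oxygen is installed, by SN2 attack of an unhindered phenoxide on an activated primary chloride. The gain is a pentameric phenol plus a six-carbon electrophile that serves every cycle. The forward step needs a base mild enough to leave the lactone of 5 intact.

30 from 29 from 28. One O–CH2Ph bond is cut (30 from 29) and two O–CH3 bonds are cut (29 from 28). The ring-forming step delivers the C1 oxygen benzylated and the C3 and C5 oxygens free, so the three oxygens are already differentiated; methyl caps make the distinction permanent and hydrogenolysis then exposes C1 alone. The forward steps need O- rather than C-methylation and a hydrogenolysis that spares diaryl and methyl ethers.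

28 back to 12. The same three cuts are repeated for ring B (28 from 25, 25 from 24 and 5), ring C (22 from 19, 19 from 18 and 5) and ring D (16 from 13, 13 from 12 and 5), each followed by the protecting-group pair (24 from 23 from 22, 18 from 17 from 16, 12 from 11 from 10). Each cycle removes one ring and always returns to the same electrophile 5, so only one building block has to be made.

10 from 7. The C3–C4 bond of ring E is cut and ring E is unfolded into the lactone ring of 7; this is the key step. The gain is the largest of the route, since the E–F diaryl ether becomes an O–CH2 ether of a commercial phenol. The demand is the one stated for 34 from 31, here on the smallest substrate.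

7 from 6 and 5. The O–CH2 bond is cut. This leaves the commercial phenol 6, which carries all of ring F, and the chloride 5.

5 from 3 (through 4), and 3 from 1 and 2. The C–Cl bond and then the O–CH2Ph bond are cut. The six carbons of every new ring thus come from 1, a commercial lactone that already has the 1,3,5-oxygen pattern. The forward steps must functionalise only the methyl group of 3 and benzylate 1 on the C4 oxygen. A single halogenation is chosen over an oxidation, reduction and Mitsunobu sequence because it is one step shorter and avoids a selenium reagent.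

## Other disconnections considered

Alternative 1: Ring D would be cut at C1–C2 and C4–C5 into the E–F keto ester A2 (a methyl 4-aryloxyacetoacetate, supplying C2, C3, C4 and the ester carbon) and the A–B–C ynoate A3 (a methyl 3-aryloxypropiolate, supplying C1, C6 and C5). In the forward step the potassium enolate of A2, made with KOC(CH3)3, would add to the oxygen-bearing alkyne carbon of A3 (C1–C2), and the aryloxy-substituted carbon of the adduct would close on the propiolate ester (C4–C5) to give the methyl resorcylate A1.
- In its favour: it is convergent, since a trimer and a dimer meet in the ring-forming step; it makes two carbon–carbon bonds at once; and the polarity of the partners fixes all four oxygens of ring D.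
- Equal or better: the Claisen closure (an aryloxy-substituted carbanion attacking an ester, driven by aromatisation) is the same type as in the chosen plan, so the two are equal there. On convergence and on the longest linear sequence this alternative would be the better.
- Against it here: it builds one ring only, so the A–B, B–C and E–F ether bonds, all equally hindered, still need another method. A3 is an ynol ether whose oxygen sits on C4 of ring C between two methoxy groups, so it must be made from a hindered phenol and its electrophilic carbon is donor-substituted and shielded. The enolate can expel the aryloxide after addition, and O-acylation of the adduct would close a lactone in place of the benzene ring, with no matched-alkoxide equilibrium to correct it. A1 keeps a CO2CH3 group on C2 that the target lacks, so a doubly ortho-substituted, hydrogen-bonded ester must be hydrolysed and decarboxylated.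
- Comparison: in structure it covers one ring where the chosen plan covers five by one repeatable operation; in mechanism the ring closure is equal but the first bond is intermolecular and hindered; in step economy the shorter linear sequence is offset by separate syntheses of A2 and A3 and by removal of the extra carbon.

Alternative 2: All ten C–O bonds at C3 and C5 of rings A to E would be traced back to C–CHO bonds, and the five ether bonds to SNAr reactions of phenoxides with 2-fluoroisophthalaldehydes such as A6, whose fluoride is activated by two ortho formyl groups. Iteration from ring F towards ring A would give the deca-aldehyde A5. In the forward key step m-chloroperbenzoic acid would convert each Ar–CHO into Ar–OCHO by Baeyer–Villiger oxidation with aryl migration (ten migrations, no ring closed) to give the decaformate A4.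
- In its favour: the formyl groups do double duty, activating the hindered C4 carbon for ether formation and then becoming the flanking hydroxyls; every ether bond is made directly and without a metal.
- Equal or better: on paper its step count is lower than that of the chosen plan, which is a point on which it would be the better. Both plans are linear, grow from ring F to ring A and cover all five ether bonds, so they are equal in scope and convergence.
- Against it here: aryl migration needs an electron-rich migrating ring, but each formyl group sits on a ring with a second formyl group and only one ortho aryloxy donor, so hydride migration, which would leave a carboxyl group, competes at each site. With ten sites in one molecule any leakage per site is multiplied, and the resulting mixtures would be hard to separate at that size. The peracid also meets the trimethoxyphenyl ring F and increasingly electron-rich product rings, which are open to hydroxylation and quinone formation. The phenoxides of the later SNAr steps are deactivated by two formyl groups, and ten aldehydes must survive repeated basic steps.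
- Comparison: the chosen plan settles each ring in one thermodynamically driven event with its oxygens already in place, whereas here the outcome rests on a single tenfold reaction at the end.

Alternative 3: Only ring A would be cut, at its C1–C2 bond (sugar C1–C6), with its six carbons traced to 2-deoxy-D-galactose A9. The A–B ether oxygen would be the sugar O4, joined at an sp3 carbon to the pentameric phenol that is 30 of the chosen route. In the forward key step Hg(OCOCF3)2, a salt of divalent mercury, in aqueous acetone would hydroxymercurate the exocyclic enol ether of the hex-5-enopyranoside A8. The hemiacetal would open to a 5-keto aldehyde and the mercury-bearing C6 would close on C1 in an aldol reaction (Ferrier carbocyclisation) to give the cyclohexanone A7. A7 as formulated has the aryloxy group trans to the benzyloxy group (the D-arabino pattern at sugar C3 and C4), whereas A9 has these oxygens cis. The aryl ether must therefore be made with inversion at C4, by an SN2 (Mitsunobu-type) reaction of the axial hydroxyl.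
- In its favour: the carbocyclisation is mild, nearly neutral and dependable for O-substituted enopyranosides, and its stereochemical outcome is irrelevant because all three stereocentres of A7 vanish on aromatisation.
- Equal or better: the ether oxygen enters at an sp3 carbon before the ring becomes aromatic, the same principle as in the chosen plan, so the two are equal there. On mildness of the ring-closing conditions this alternative is the better.
- Against it here: it addresses one ring of six, so 30 must still be made and the sequence could at best replace steps 19 to 21. The oxidation level does not match: A7 has one ketone and two carbinol carbons where ring A needs three enol-level carbons. Debenzylation and two oxidations next to a ketone would be needed, and β-elimination of water or benzyl alcohol, which aromatises with loss of an oxygen, is the easier path. Etherification of a secondary sugar carbon by a bulky phenol is far less certain than attack on the primary CH2Cl of 5. The way from A9 to A8 costs many steps, and a toxic mercury salt is used.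
- Comparison: in step economy it is clearly the poorer, at roughly ten steps for one ring against three in the chosen plan.

Key step: step 4

Remarks before the steps
- Ring numbering is as defined under "Structural features". Shorthand for the aryl groups: ArF = 3,4,5-trimethoxyphenyl; ArEF = 3,5-dimethoxy-4-(ArF-oxy)phenyl; ArDEF = 3,5-dimethoxy-4-(ArEF-oxy)phenyl; ArCDEF = 3,5-dimethoxy-4-(ArDEF-oxy)phenyl; ArBCDEF = 3,5-dimethoxy-4-(ArCDEF-oxy)phenyl.
- Correction on geometry: the ring-opened enoate that keeps the geometry of the lactone double bond has the ester cis to the CH2C(O) arm. By the sequence rules (CO2R over H, OCH2Ph over CH2) this is the (2E) isomer. A (2Z) isomer would hold the ester away from the ketone arm and could not cyclise.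
- Assumption: sodium benzyloxide is used as the commercial 1 M solution in benzyl alcohol, and all operations on free phenols or phenoxides are run under argon with degassed solvents.

## Steps

Step 1
Reactants: 1 4-hydroxy-6-methyl-2H-pyran-2-one; 2 benzyl bromide
Product: 3 4-(benzyloxy)-6-methyl-2H-pyran-2-one
Conditions: K2CO3, DMF, 50 °C
Reagents that add atoms: none
Why: Williamson O-alkylation of a vinylogous acid: the carbonate-derived anion of 1 is benzylated on the C4 oxygen in a dipolar aprotic solvent, the usual outcome for this lactone with alkyl halides; C3-benzylation and alkylation of the carbonyl oxygen are the minor competitors and are removed by crystallisation.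

Step 2
Reactants: 3 4-(benzyloxy)-6-methyl-2H-pyran-2-one
Product: 5 4-(benzyloxy)-6-(chloromethyl)-2H-pyran-2-one, via lithium dienolate 4 (not isolated)
Conditions: LiN(SiMe3)2, THF, −78 °C; then added by cannula to C2Cl6, THF, −78 → −40 °C; aq. NH4Cl
Reagents that add atoms: hexachloroethane, ClC(Cl)(Cl)C(Cl)(Cl)Cl
Why: Vinylogous deprotonation of the 6-methyl group of a 4-alkoxy-6-methylpyran-2-one gives the extended dienolate 4, which reacts with electrophiles at the exocyclic carbon, and hexachloroethane acts as a Cl+ donor (enolate chlorination, as used for the related 6-methyl-1,3-dioxin-4-ones); inverse addition into excess C2Cl6 keeps 5 away from unreacted 4 and so suppresses proton transfer and double chlorination, and the far less acidic benzylic CH2 is untouched at −78 °C.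

Step 3
Reactants: 6 3,4,5-trimethoxyphenol; 5 4-(benzyloxy)-6-(chloromethyl)-2H-pyran-2-one
Product: 7 4-(benzyloxy)-6-[(3,4,5-trimethoxyphenoxy)methyl]-2H-pyran-2-one
Conditions: K2CO3, DMF, 40 °C, Ar
Reagents that add atoms: none
Why: Williamson ether synthesis: the unhindered phenoxide of 6 displaces chloride from the primary CH2Cl of 5, which is activated like an allylic halide conjugated to an ester, while carbonate is too weak to open the lactone; this step places the oxygen that becomes the E–F diaryl ether oxygen.

Step 4
Reactants: 7 4-(benzyloxy)-6-[(3,4,5-trimethoxyphenoxy)methyl]-2H-pyran-2-one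
Product: 10 5-(benzyloxy)-2-(3,4,5-trimethoxyphenoxy)benzene-1,3-diol (rings E–F), via ring-opened (2E)-enoate 8 (not isolated), via cyclohexadienone tautomer 9 (not isolated)
Conditions: NaOCH2Ph (3 equiv, 1 M in PhCH2OH), THF, 0 → 65 °C, Ar; then 1 M HCl, 0 °C
Reagents that add atoms: none
Why: Benzyloxide adds to the lactone carbonyl of 7 and the acyl–oxygen bond breaks, which gives the sodium dienolate of 8; the enoate is (2E) because the ester stays cis to the CH2C(O) arm, as it was in the ring. Proton exchange with benzyl alcohol makes the less stable enolate at the aryloxymethyl carbon available (that CH2 is acidified by the ketone and by the aryloxy oxygen), and this carbanion attacks the ester carbonyl in an intramolecular Claisen (Dieckmann-type) condensation that forms the C3–C4 bond of ring E. The closure is 6-(enolendo)-exo-trig and is the only ring closed; loss of benzyloxide gives 9, which tautomerises to the resorcinol 10, held as its disodium salt until the acid quench. The closest known reaction type is the base-mediated recyclisation of 4-alkoxy-6-methylpyran-2-ones and of 3,5-dioxohexanoates to phloroglucinol monoethers. No stereocentre is formed. Three selectivities are needed: addition at the lactone carbonyl and not net loss of the 4-alkoxy group, which the matched alkoxide secures because addition–elimination at C4 only returns 7; C-acylation and not O-acylation, which is secured because O-closure merely re-forms 7 and is reversible while C-closure is removed from the equilibrium by aromatisation and phenoxide formation; and closure through the aryloxymethyl carbon, which is secured because the more acidic CH2 between the ketone and the enol ether could only give a four-membered ring. More than two equivalents of base are used because 10 consumes two.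

Step 5
Reactants: 10 5-(benzyloxy)-2-(3,4,5-trimethoxyphenoxy)benzene-1,3-diol
Product: 11 5-(benzyloxy)-1,3-dimethoxy-2-(3,4,5-trimethoxyphenoxy)benzene
Conditions: MeI, K2CO3, DMF, rt, Ar
Reagents that add atoms: iodomethane, CI
Why: Williamson O-methylation of both phenols with carbonate in a dipolar aprotic solvent, which favours O- over C-alkylation of the resorcinol; the benzyl ether is inert and now marks the C1 oxygen of ring E as the only one that can be freed by hydrogenolysis.

Step 6
Reactants: 11 5-(benzyloxy)-1,3-dimethoxy-2-(3,4,5-trimethoxyphenoxy)benzene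
Product: 12 3,5-dimethoxy-4-(3,4,5-trimethoxyphenoxy)phenol (ArEF–OH)
Conditions: H2 (1 atm), 10% Pd/C, EtOAc–MeOH, rt
Reagents that add atoms: none
Why: Catalytic hydrogenolysis of the benzyl aryl ether over zerovalent palladium on carbon frees the C1 phenol of ring E only; aryl methyl ethers and diaryl ethers are not cleaved under these conditions.

Step 7
Reactants: 12 3,5-dimethoxy-4-(3,4,5-trimethoxyphenoxy)phenol; 5 4-(benzyloxy)-6-(chloromethyl)-2H-pyran-2-one
Product: 13 4-(benzyloxy)-6-[(ArEF-oxy)methyl]-2H-pyran-2-one
Conditions: K2CO3, DMF, 40 °C, Ar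
Reagents that add atoms: none
Why: Williamson etherification as in step 3: the phenoxide of 12 (C1 oxygen of ring E, no ortho substituent) displaces chloride from 5, and this oxygen becomes the D–E diaryl ether oxygen.

Step 8
Reactants: 13 4-(benzyloxy)-6-[(ArEF-oxy)methyl]-2H-pyran-2-one
Product: 16 5-(benzyloxy)-2-(ArEF-oxy)benzene-1,3-diol (rings D–F), via ring-opened (2E)-enoate 14 (not isolated), via cyclohexadienone tautomer 15 (not isolated)
Conditions: NaOCH2Ph (3 equiv, 1 M in PhCH2OH), THF, 0 → 65 °C, Ar; then 1 M HCl, 0 °C
Reagents that add atoms: none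
Why: Lactone opening and Claisen reclosure as in step 4: benzyloxide opens 13 to 14, the aryloxymethyl carbanion closes on the benzyl ester (6-exo-trig) to form the C3–C4 bond of ring D, and 15 tautomerises to the aromatic diol; the methyl and diaryl ethers of rings E and F are inert to alkoxide.

Step 9
Reactants: 16 5-(benzyloxy)-2-(ArEF-oxy)benzene-1,3-diol
Product: 17 5-(benzyloxy)-1,3-dimethoxy-2-(ArEF-oxy)benzene
Conditions: MeI, K2CO3, DMF, rt, Ar
Reagents that add atoms: iodomethane, CI
Why: Williamson O-methylation as in step 5, capping the C3 and C5 oxygens of ring D.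

Step 10
Reactants: 17 5-(benzyloxy)-1,3-dimethoxy-2-(ArEF-oxy)benzene
Product: 18 4-(ArEF-oxy)-3,5-dimethoxyphenol (ArDEF–OH)
Conditions: H2 (1 atm), 10% Pd/C, EtOAc–MeOH, rt
Reagents that add atoms: none
Why: Hydrogenolysis of the single benzyl ether as in step 6, freeing the C1 phenol of ring D.

Step 11
Reactants: 18 4-(ArEF-oxy)-3,5-dimethoxyphenol; 5 4-(benzyloxy)-6-(chloromethyl)-2H-pyran-2-one
Product: 19 4-(benzyloxy)-6-[(ArDEF-oxy)methyl]-2H-pyran-2-one
Conditions: K2CO3, DMF, 40 °C, Ar
Reagents that add atoms: none
Why: Williamson etherification as in step 3; the new O–CH2 oxygen becomes the C–D diaryl ether oxygen.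

Step 12
Reactants: 19 4-(benzyloxy)-6-[(ArDEF-oxy)methyl]-2H-pyran-2-one
Product: 22 5-(benzyloxy)-2-(ArDEF-oxy)benzene-1,3-diol (rings C–F), via ring-opened (2E)-enoate 20 (not isolated), via cyclohexadienone tautomer 21 (not isolated)
Conditions: NaOCH2Ph (3 equiv, 1 M in PhCH2OH), THF, 0 → 65 °C, Ar; then 1 M HCl, 0 °C
Reagents that add atoms: none
Why: Lactone opening and Claisen reclosure as in step 4, forming the C3–C4 bond of ring C by 6-exo-trig closure of the aryloxymethyl carbanion on the benzyl ester of 20, followed by tautomerisation of 21.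

Step 13
Reactants: 22 5-(benzyloxy)-2-(ArDEF-oxy)benzene-1,3-diol
Product: 23 5-(benzyloxy)-1,3-dimethoxy-2-(ArDEF-oxy)benzene
Conditions: MeI, K2CO3, DMF, rt, Ar
Reagents that add atoms: iodomethane, CI
Why: Williamson O-methylation as in step 5, capping the C3 and C5 oxygens of ring C.

Step 14
Reactants: 23 5-(benzyloxy)-1,3-dimethoxy-2-(ArDEF-oxy)benzene
Product: 24 4-(ArDEF-oxy)-3,5-dimethoxyphenol (ArCDEF–OH)
Conditions: H2 (1 atm), 10% Pd/C, THF–MeOH, rt
Reagents that add atoms: none
Why: Hydrogenolysis of the single benzyl ether as in step 6, freeing the C1 phenol of ring C.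

Step 15
Reactants: 24 4-(ArDEF-oxy)-3,5-dimethoxyphenol; 5 4-(benzyloxy)-6-(chloromethyl)-2H-pyran-2-one
Product: 25 4-(benzyloxy)-6-[(ArCDEF-oxy)methyl]-2H-pyran-2-one
Conditions: K2CO3, DMF, 40 °C, Ar
Reagents that add atoms: none
Why: Williamson etherification as in step 3; the new O–CH2 oxygen becomes the B–C diaryl ether oxygen.

Step 16
Reactants: 25 4-(benzyloxy)-6-[(ArCDEF-oxy)methyl]-2H-pyran-2-one
Product: 28 5-(benzyloxy)-2-(ArCDEF-oxy)benzene-1,3-diol (rings B–F), via ring-opened (2E)-enoate 26 (not isolated), via cyclohexadienone tautomer 27 (not isolated)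
Conditions: NaOCH2Ph (3 equiv, 1 M in PhCH2OH), THF, 0 → 65 °C, Ar; then 1 M HCl, 0 °C
Reagents that add atoms: none
Why: Lactone opening and Claisen reclosure as in step 4, forming the C3–C4 bond of ring B by 6-exo-trig closure of the aryloxymethyl carbanion on the benzyl ester of 26, followed by tautomerisation of 27.

Step 17
Reactants: 28 5-(benzyloxy)-2-(ArCDEF-oxy)benzene-1,3-diol
Product: 29 5-(benzyloxy)-1,3-dimethoxy-2-(ArCDEF-oxy)benzene
Conditions: MeI, K2CO3, DMF, rt, Ar
Reagents that add atoms: iodomethane, CI
Why: Williamson O-methylation as in step 5, capping the C3 and C5 oxygens of ring B.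

Step 18
Reactants: 29 5-(benzyloxy)-1,3-dimethoxy-2-(ArCDEF-oxy)benzene
Product: 30 4-(ArCDEF-oxy)-3,5-dimethoxyphenol (ArBCDEF–OH)
Conditions: H2 (1 atm), 10% Pd/C, THF–MeOH, rt
Reagents that add atoms: none
Why: Hydrogenolysis of the single benzyl ether as in step 6, freeing the C1 phenol of ring B.

Step 19
Reactants: 30 4-(ArCDEF-oxy)-3,5-dimethoxyphenol; 5 4-(benzyloxy)-6-(chloromethyl)-2H-pyran-2-one
Product: 31 4-(benzyloxy)-6-[(ArBCDEF-oxy)methyl]-2H-pyran-2-one
Conditions: K2CO3, DMF, 40 °C, Ar
Reagents that add atoms: none
Why: Williamson etherification as in step 3; the new O–CH2 oxygen becomes the A–B diaryl ether oxygen.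

Step 20
Reactants: 31 4-(benzyloxy)-6-[(ArBCDEF-oxy)methyl]-2H-pyran-2-one
Product: 34 5-(benzyloxy)-2-(ArBCDEF-oxy)benzene-1,3-diol (rings A–F), via ring-opened (2E)-enoate 32 (not isolated), via cyclohexadienone tautomer 33 (not isolated)
Conditions: NaOCH2Ph (3 equiv, 1 M in PhCH2OH), THF, 0 → 65 °C, Ar; then 1 M HCl, 0 °C
Reagents that add atoms: none
Why: Lactone opening and Claisen reclosure as in step 4, forming the C3–C4 bond of ring A by 6-exo-trig closure of the aryloxymethyl carbanion on the benzyl ester of 32, followed by tautomerisation of 33; the two hydroxyls of ring A are left free because they are wanted in the target.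

Step 21
Reactants: 34 5-(benzyloxy)-2-(ArBCDEF-oxy)benzene-1,3-diol
Product: 35 target hexamer, 2-{4-[4-(4-{4-[(3,4,5-trihydroxyphenyl)oxy]-3,5-dihydroxyphenoxy}-3,5-dihydroxyphenoxy)-3,5-dihydroxyphenoxy]-3,5-dihydroxyphenoxy}benzene-1,3,5-triol
Conditions: BBr3 (40 equiv), C6HMe5 (5 equiv), CH2Cl2, −78 °C → rt, Ar; then H2O, 0 °C
Reagents that add atoms: none
Why: Lewis-acid ether cleavage: BBr3 coordinates each alkyl aryl ether oxygen and bromide attacks the methyl carbon (SN2), while the benzyl group leaves as a benzylic cation equivalent that pentamethylbenzene captures (Friedel–Crafts), so the electron-rich rings are not C-benzylated; diaryl ether oxygens carry no sp3 carbon and survive, and aqueous work-up releases the fourteen phenols.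

## Compound list

1 | 4-hydroxy-6-methyl-2H-pyran-2-one | CC1=CC(O)=CC(=O)O1 | starting material
2 | benzyl bromide | BrCc1ccccc1 | starting material
3 | 4-(benzyloxy)-6-methyl-2H-pyran-2-one | CC1=CC(OCc2ccccc2)=CC(=O)O1 | intermediate
4 | lithium 4-(benzyloxy)-6-methylidene-6H-pyran-2-olate (lithium dienolate of 3) | C=C1C=C(OCc2ccccc2)C=C([O-])O1.[Li+] | intermediate (not isolated)
5 | 4-(benzyloxy)-6-(chloromethyl)-2H-pyran-2-one | ClCC1=CC(OCc2ccccc2)=CC(=O)O1 | intermediate
6 | 3,4,5-trimethoxyphenol | COc1cc(O)cc(OC)c1OC | starting material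
7 | 4-(benzyloxy)-6-[(3,4,5-trimethoxyphenoxy)methyl]-2H-pyran-2-one | O=C1C=C(OCc2ccccc2)C=C(COc3cc(OC)c(OC)c(OC)c3)O1 | intermediate
8 | benzyl (2E)-3-(benzyloxy)-5-oxo-6-(3,4,5-trimethoxyphenoxy)hex-2-enoate | O=C(OCc1ccccc1)/C=C(/OCc2ccccc2)CC(=O)COc3cc(OC)c(OC)c(OC)c3 | intermediate (not isolated)
9 | 5-(benzyloxy)-3-hydroxy-2-(3,4,5-trimethoxyphenoxy)cyclohexa-2,4-dien-1-one | O=C1CC(OCc2ccccc2)=CC(O)=C1Oc3cc(OC)c(OC)c(OC)c3 | intermediate (not isolated)
10 | 5-(benzyloxy)-2-(3,4,5-trimethoxyphenoxy)benzene-1,3-diol (rings E–F) | Oc1cc(OCc2ccccc2)cc(O)c1Oc3cc(OC)c(OC)c(OC)c3 | intermediate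
11 | 5-(benzyloxy)-1,3-dimethoxy-2-(3,4,5-trimethoxyphenoxy)benzene | COc1cc(OCc2ccccc2)cc(OC)c1Oc3cc(OC)c(OC)c(OC)c3 | intermediate
12 | 3,5-dimethoxy-4-(3,4,5-trimethoxyphenoxy)phenol (ArEF–OH) | Oc1cc(OC)c(Oc2cc(OC)c(OC)c(OC)c2)c(OC)c1 | intermediate
13 | 4-(benzyloxy)-6-{[3,5-dimethoxy-4-(3,4,5-trimethoxyphenoxy)phenoxy]methyl}-2H-pyran-2-one | O=C1C=C(OCc2ccccc2)C=C(COc3cc(OC)c(Oc4cc(OC)c(OC)c(OC)c4)c(OC)c3)O1 | intermediate
14 | benzyl (2E)-3-(benzyloxy)-6-(ArEF-oxy)-5-oxohex-2-enoate | O=C(OCc1ccccc1)/C=C(/OCc2ccccc2)CC(=O)COc3cc(OC)c(Oc4cc(OC)c(OC)c(OC)c4)c(OC)c3 | intermediate (not isolated)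
15 | 5-(benzyloxy)-3-hydroxy-2-(ArEF-oxy)cyclohexa-2,4-dien-1-one | O=C1CC(OCc2ccccc2)=CC(O)=C1Oc3cc(OC)c(Oc4cc(OC)c(OC)c(OC)c4)c(OC)c3 | intermediate (not isolated)
16 | 5-(benzyloxy)-2-(ArEF-oxy)benzene-1,3-diol (rings D–F) | Oc1cc(OCc2ccccc2)cc(O)c1Oc3cc(OC)c(Oc4cc(OC)c(OC)c(OC)c4)c(OC)c3 | intermediate
17 | 5-(benzyloxy)-1,3-dimethoxy-2-(ArEF-oxy)benzene | COc1cc(OCc2ccccc2)cc(OC)c1Oc3cc(OC)c(Oc4cc(OC)c(OC)c(OC)c4)c(OC)c3 | intermediate
18 | 4-(ArEF-oxy)-3,5-dimethoxyphenol (ArDEF–OH) | Oc1cc(OC)c(Oc2cc(OC)c(Oc3cc(OC)c(OC)c(OC)c3)c(OC)c2)c(OC)c1 | intermediate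
19 | 4-(benzyloxy)-6-[(ArDEF-oxy)methyl]-2H-pyran-2-one | O=C1C=C(OCc2ccccc2)C=C(COc3cc(OC)c(Oc4cc(OC)c(Oc5cc(OC)c(OC)c(OC)c5)c(OC)c4)c(OC)c3)O1 | intermediate
20 | benzyl (2E)-3-(benzyloxy)-6-(ArDEF-oxy)-5-oxohex-2-enoate | O=C(OCc1ccccc1)/C=C(/OCc2ccccc2)CC(=O)COc3cc(OC)c(Oc4cc(OC)c(Oc5cc(OC)c(OC)c(OC)c5)c(OC)c4)c(OC)c3 | intermediate (not isolated)
21 | 5-(benzyloxy)-3-hydroxy-2-(ArDEF-oxy)cyclohexa-2,4-dien-1-one | O=C1CC(OCc2ccccc2)=CC(O)=C1Oc3cc(OC)c(Oc4cc(OC)c(Oc5cc(OC)c(OC)c(OC)c5)c(OC)c4)c(OC)c3 | intermediate (not isolated)
22 | 5-(benzyloxy)-2-(ArDEF-oxy)benzene-1,3-diol (rings C–F) | Oc1cc(OCc2ccccc2)cc(O)c1Oc3cc(OC)c(Oc4cc(OC)c(Oc5cc(OC)c(OC)c(OC)c5)c(OC)c4)c(OC)c3 | intermediate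
23 | 5-(benzyloxy)-1,3-dimethoxy-2-(ArDEF-oxy)benzene | COc1cc(OCc2ccccc2)cc(OC)c1Oc3cc(OC)c(Oc4cc(OC)c(Oc5cc(OC)c(OC)c(OC)c5)c(OC)c4)c(OC)c3 | intermediate
24 | 4-(ArDEF-oxy)-3,5-dimethoxyphenol (ArCDEF–OH) | Oc1cc(OC)c(Oc2cc(OC)c(Oc3cc(OC)c(Oc4cc(OC)c(OC)c(OC)c4)c(OC)c3)c(OC)c2)c(OC)c1 | intermediate
25 | 4-(benzyloxy)-6-[(ArCDEF-oxy)methyl]-2H-pyran-2-one | O=C1C=C(OCc2ccccc2)C=C(COc3cc(OC)c(Oc4cc(OC)c(Oc5cc(OC)c(Oc6cc(OC)c(OC)c(OC)c6)c(OC)c5)c(OC)c4)c(OC)c3)O1 | intermediate
26 | benzyl (2E)-3-(benzyloxy)-6-(ArCDEF-oxy)-5-oxohex-2-enoate | O=C(OCc1ccccc1)/C=C(/OCc2ccccc2)CC(=O)COc3cc(OC)c(Oc4cc(OC)c(Oc5cc(OC)c(Oc6cc(OC)c(OC)c(OC)c6)c(OC)c5)c(OC)c4)c(OC)c3 | intermediate (not isolated)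
27 | 5-(benzyloxy)-3-hydroxy-2-(ArCDEF-oxy)cyclohexa-2,4-dien-1-one | O=C1CC(OCc2ccccc2)=CC(O)=C1Oc3cc(OC)c(Oc4cc(OC)c(Oc5cc(OC)c(Oc6cc(OC)c(OC)c(OC)c6)c(OC)c5)c(OC)c4)c(OC)c3 | intermediate (not isolated)
28 | 5-(benzyloxy)-2-(ArCDEF-oxy)benzene-1,3-diol (rings B–F) | Oc1cc(OCc2ccccc2)cc(O)c1Oc3cc(OC)c(Oc4cc(OC)c(Oc5cc(OC)c(Oc6cc(OC)c(OC)c(OC)c6)c(OC)c5)c(OC)c4)c(OC)c3 | intermediate
29 | 5-(benzyloxy)-1,3-dimethoxy-2-(ArCDEF-oxy)benzene | COc1cc(OCc2ccccc2)cc(OC)c1Oc3cc(OC)c(Oc4cc(OC)c(Oc5cc(OC)c(Oc6cc(OC)c(OC)c(OC)c6)c(OC)c5)c(OC)c4)c(OC)c3 | intermediate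
30 | 4-(ArCDEF-oxy)-3,5-dimethoxyphenol (ArBCDEF–OH) | Oc1cc(OC)c(Oc2cc(OC)c(Oc3cc(OC)c(Oc4cc(OC)c(Oc5cc(OC)c(OC)c(OC)c5)c(OC)c4)c(OC)c3)c(OC)c2)c(OC)c1 | intermediate
31 | 4-(benzyloxy)-6-[(ArBCDEF-oxy)methyl]-2H-pyran-2-one | O=C1C=C(OCc2ccccc2)C=C(COc3cc(OC)c(Oc4cc(OC)c(Oc5cc(OC)c(Oc6cc(OC)c(Oc7cc(OC)c(OC)c(OC)c7)c(OC)c6)c(OC)c5)c(OC)c4)c(OC)c3)O1 | intermediate
32 | benzyl (2E)-3-(benzyloxy)-6-(ArBCDEF-oxy)-5-oxohex-2-enoate | O=C(OCc1ccccc1)/C=C(/OCc2ccccc2)CC(=O)COc3cc(OC)c(Oc4cc(OC)c(Oc5cc(OC)c(Oc6cc(OC)c(Oc7cc(OC)c(OC)c(OC)c7)c(OC)c6)c(OC)c5)c(OC)c4)c(OC)c3 | intermediate (not isolated)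
33 | 5-(benzyloxy)-3-hydroxy-2-(ArBCDEF-oxy)cyclohexa-2,4-dien-1-one | O=C1CC(OCc2ccccc2)=CC(O)=C1Oc3cc(OC)c(Oc4cc(OC)c(Oc5cc(OC)c(Oc6cc(OC)c(Oc7cc(OC)c(OC)c(OC)c7)c(OC)c6)c(OC)c5)c(OC)c4)c(OC)c3 | intermediate (not isolated)
34 | 5-(benzyloxy)-2-(ArBCDEF-oxy)benzene-1,3-diol (rings A–F) | Oc1cc(OCc2ccccc2)cc(O)c1Oc3cc(OC)c(Oc4cc(OC)c(Oc5cc(OC)c(Oc6cc(OC)c(Oc7cc(OC)c(OC)c(OC)c7)c(OC)c6)c(OC)c5)c(OC)c4)c(OC)c3 | intermediate
35 | target hexamer (CNP0187343.0; ring A 2,4,6-trihydroxyphenyl, rings B–E 3,5-dihydroxy-1,4-phenylene dioxy, ring F 3,4,5-trihydroxyphenyl) | Oc1cc(O)c(Oc2cc(O)c(Oc3cc(O)c(Oc4cc(O)c(Oc5cc(O)c(Oc6cc(O)c(O)c(O)c6)c(O)c5)c(O)c4)c(O)c3)c(O)c2)c(O)c1 | target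

## Step count and least certain steps

Total step count: 21. Longest linear sequence: 21 steps (1 to 35); the chloride 5 is made once in steps 1 and 2 and re-enters in steps 3, 7, 11, 15 and 19.

Step 4 (key step, and its repeats in steps 8, 12, 16 and 20). The most likely failure is slow Claisen closure, because the ring-opened material rests as the stabilised dienolate deprotonated between the ketone and the enol ether. That leaves time for irreversible diversion: ester saponification by adventitious hydroxide, alkoxide addition at C6 of the lactone with opening to a carboxylate, or intermolecular aldol condensation. The fallback separates the two events and replaces the equilibrating alkoxide by a kinetic dianion. It sets out from 7, which is opened with NaOCH2Ph (1.1 equiv) at 0 °C and quenched with acetic acid so that the enoate 8 is isolated. Compound 8 is then treated with LiN(i-Pr)2 (2.5 equiv) in THF at −78 → 0 °C; the 1,3-dianion acylates itself at its terminal aryloxymethyl carbon (the classical polyketide-type cyclisation) and acid work-up returns to the route at 10. No new compound is made.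

Step 2. The most likely failure is proton transfer from 5 to unreacted 4, leading to double chlorination and recovered 3, or alkylation of 4 by 5 to give dimers. The fallback is known chemistry of the 4-methoxy analogue and sets out from 3. Oxidation of the methyl group with SeO2 (dioxane, 160 °C, sealed vessel) gives 4-(benzyloxy)-2-oxo-2H-pyran-6-carbaldehyde F1, and NaBH4 (MeOH, 0 °C) reduces it to 4-(benzyloxy)-6-(hydroxymethyl)-2H-pyran-2-one F2. F2 is joined to 6 by Mitsunobu etherification (PPh3, DIAD, THF), which returns to the route at 7; the same coupling with 12, 18, 24 and 30 returns at 13, 19, 25 and 31. This costs one more step and a toxic selenium reagent.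

Step 21. The most likely failures are incomplete cleavage of some of the twelve ethers, retention of boron on the pyrogallol ring, and air oxidation of the polyphenol during aqueous isolation. The fallback sets out from 34. After the same BBr3/C6HMe5 cleavage the mixture is quenched with methanol and evaporated, which removes boron as B(OCH3)3, and the crude product is acetylated under argon (Ac2O, pyridine) to the tetradecaacetate of the target F3. F3 is stable and can be purified on silica. Acid-catalysed methanolysis (HCl from AcCl in degassed MeOH, rt) then returns to the route at 35 without ever forming a phenoxide.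

Step 5 (and its repeats in steps 9, 13 and 17). The most likely failure is C-methylation at the ring carbons between the oxygens, since the resorcinolate is an ambident nucleophile, or incomplete methylation of the hydroxyls next to the aryloxy group. The fallback sets out from 10 and methylates under Mitsunobu conditions (MeOH, PPh3, DIAD, THF), in which the phenol oxygen attacks a methoxyphosphonium ion and no free phenoxide and alkyl halide are present together; it returns to the route at 11. No new compound is made.

## Further compounds

F1 | step 2 | 4-(benzyloxy)-2-oxo-2H-pyran-6-carbaldehyde | O=CC1=CC(OCc2ccccc2)=CC(=O)O1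
F2 | step 2 | 4-(benzyloxy)-6-(hydroxymethyl)-2H-pyran-2-one | OCC1=CC(OCc2ccccc2)=CC(=O)O1
F3 | step 21 | tetradecaacetate of 35 | CC(=O)Oc1cc(OC(C)=O)c(Oc2cc(OC(C)=O)c(Oc3cc(OC(C)=O)c(Oc4cc(OC(C)=O)c(Oc5cc(OC(C)=O)c(Oc6cc(OC(C)=O)c(OC(C)=O)c(OC(C)=O)c6)c(OC(C)=O)c5)c(OC(C)=O)c4)c(OC(C)=O)c3)c(OC(C)=O)c2)c(OC(C)=O)c1
F0 | step 4 | none | none
F0 | step 5 | none | none
A1 | alternative 1 | hexamer with ring D as methyl 2-aryloxy-4,6-dihydroxybenzoate (ester on C2 of ring D), other rings permethylated | COC(=O)c1c(O)c(Oc2cc(OC)c(Oc3cc(OC)c(OC)c(OC)c3)c(OC)c2)c(O)cc1Oc4c(OC)cc(Oc5c(OC)cc(Oc6c(OC)cc(OC)cc6OC)cc5OC)cc4OC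
A2 | alternative 1 | methyl 4-[3,5-dimethoxy-4-(3,4,5-trimethoxyphenoxy)phenoxy]-3-oxobutanoate | COC(=O)CC(=O)COc1cc(OC)c(Oc2cc(OC)c(OC)c(OC)c2)c(OC)c1
A3 | alternative 1 | methyl 3-{2,6-dimethoxy-4-[2,6-dimethoxy-4-(2,4,6-trimethoxyphenoxy)phenoxy]phenoxy}prop-2-ynoate | COC(=O)C#COc1c(OC)cc(Oc2c(OC)cc(Oc3c(OC)cc(OC)cc3OC)cc2OC)cc1OC
A4 | alternative 2 | hexamer decaformate (formyloxy on C3 and C5 of rings A–E, methoxy on C1 of ring A, ring F trimethoxy) | COc1cc(OC=O)c(Oc2cc(OC=O)c(Oc3cc(OC=O)c(Oc4cc(OC=O)c(Oc5cc(OC=O)c(Oc6cc(OC)c(OC)c(OC)c6)c(OC=O)c5)c(OC=O)c4)c(OC=O)c3)c(OC=O)c2)c(OC=O)c1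
A5 | alternative 2 | hexamer deca-aldehyde (formyl on C3 and C5 of rings A–E, methoxy on C1 of ring A, ring F trimethoxy) | COc1cc(C=O)c(Oc2cc(C=O)c(Oc3cc(C=O)c(Oc4cc(C=O)c(Oc5cc(C=O)c(Oc6cc(OC)c(OC)c(OC)c6)c(C=O)c5)c(C=O)c4)c(C=O)c3)c(C=O)c2)c(C=O)c1
A6 | alternative 2 | 5-(benzyloxy)-2-fluorobenzene-1,3-dicarbaldehyde | O=Cc1cc(OCc2ccccc2)cc(C=O)c1F
A7 | alternative 3 | (2S,3R,5R)-2-(ArBCDEF-oxy)-3-(benzyloxy)-5-hydroxycyclohexan-1-one (hydroxyl trans to benzyloxy, aryloxy trans to benzyloxy) | O=C1C[C@H](O)C[C@@H](OCc2ccccc2)[C@@H]1Oc3cc(OC)c(Oc4cc(OC)c(Oc5cc(OC)c(Oc6cc(OC)c(Oc7cc(OC)c(OC)c(OC)c7)c(OC)c6)c(OC)c5)c(OC)c4)c(OC)c3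
A8 | alternative 3 | methyl 4-O-(ArBCDEF)-3-O-benzyl-2,6-dideoxy-α-D-arabino-hex-5-enopyranoside | C=C1[C@H]([C@@H](C[C@H](O1)OC)OCc2ccccc2)Oc3cc(OC)c(Oc4cc(OC)c(Oc5cc(OC)c(Oc6cc(OC)c(Oc7cc(OC)c(OC)c(OC)c7)c(OC)c6)c(OC)c5)c(OC)c4)c(OC)c3
A9 | alternative 3 | 2-deoxy-D-galactose (2-deoxy-D-lyxo-hexopyranose, anomeric mixture) | C([C@@H]1[C@@H]([C@@H](CC(O1)O)O)O)O
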